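## Retrosynthetic overview

1. Target ⇒ its hexa-O-benzyl ether (hydrogenolysis last) ⇒ C4–C6 Friedel–Crafts disconnection into a C4-alkoxy (2R,3S)-tri-O-benzylfisetinidol (electrophile) and (2S,3S)-tri-O-benzyl-ent-epifisetinidol (nucleophile).
2. Electrophile ⇐ DDQ oxidation at C4–H of the (2R,3S)-trans-flavan-3-ol; nucleophile ⇐ C3 inversion (oxidation, then bulky hydride) of the (2S,3R) enantiomer.
3. Both trans-flavan-3-ol enantiomers ⇐ one achiral (E)-2-cinnamylphenol, by a peptide-peracid asymmetric epoxidation with in-flask 6-endo phenol opening, run with the two hands of the catalyst (sets C2 and C3, closes the pyran ring).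
4. Cinnamylphenol ⇐ 2'-hydroxychalcone (reductive deoxygenation) ⇐ benzyl-protected acetophenone + benzaldehyde (Claisen–Schmidt).
5. Ring order: the aromatic rings are bought; the pyran ring of each unit is closed in the asymmetric step; the two units are joined afterwards and no ring is formed later.

Assumption: the hand of the peptide catalyst that gives the (2S,3S)-epoxide 7 is called P and is assigned in a first run by chiral HPLC (its mirror image ent-P then gives 10); 9 is drawn as its 4β epimer, but either C4 epimer serves.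

Catalyst P = Boc-D-Asp(OH)-D-Pro-L-Val-NH-(S)-CH(CH3)Ph or Boc-L-Asp(OH)-L-Pro-D-Val-NH-(R)-CH(CH3)Ph (free Asp side-chain acid), whichever has the handedness that delivers 7; ent-P = the other of the two. DIC = iPrN=C=NiPr; DMAP = 4-(dimethylamino)pyridine; CSA = camphor-10-sulfonic acid.

## Route

Step 1
Reactants: 1 1-[4-(benzyloxy)-2-hydroxyphenyl]ethanone; 2 3,4-bis(benzyloxy)benzaldehyde
Product: 3 (E)-1-[4-(benzyloxy)-2-hydroxyphenyl]-3-[3,4-bis(benzyloxy)phenyl]prop-2-en-1-one
Conditions: KOH (50% aq.), EtOH/THF, rt, 36 h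
Reagents that add atoms: none
Why: Claisen–Schmidt aldol condensation, in which the acetophenone enolate adds to the non-enolisable aldehyde and E1cB dehydration gives the E-chalcone, the benzyl ethers being base-stable.

Step 2
Reactants: 3 (E)-1-[4-(benzyloxy)-2-hydroxyphenyl]-3-[3,4-bis(benzyloxy)phenyl]prop-2-en-1-one
Product: 6 (E)-5-(benzyloxy)-2-{3-[3,4-bis(benzyloxy)phenyl]prop-2-en-1-yl}phenol, via aryl ethyl carbonate 4 (not isolated), via ortho-quinone methide 5 (not isolated)
Conditions: ClCO2Et, Et3N, THF, 0 °C; then NaBH4, H2O/THF, 0 °C → rt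
Reagents that add atoms: none
Why: Carbonate-assisted reductive deoxygenation in one pot: NaBH4 reduces the ketone, the ethoxycarbonyl group shifts to the new alkoxide and is expelled to give quinone methide 5, which takes a second hydride at the methide carbon (1,4-addition) and leaves the E-styrene double bond in place.

Step 3
Reactants: 6 (E)-5-(benzyloxy)-2-{3-[3,4-bis(benzyloxy)phenyl]prop-2-en-1-yl}phenol
Product: 8 (2R,3S)-7-(benzyloxy)-2-[3,4-bis(benzyloxy)phenyl]chroman-3-ol, via (2S,3S)-epoxyphenol 7 (not isolated)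
Conditions: P (10 mol%), DIC (2 equiv), 30% aq. H2O2 (2.5 equiv), DMAP (10 mol%), CH2Cl2, 0 °C; then CSA (5 mol%), 0 °C → rt
Reagents that add atoms: hydrogen peroxide, OO
Why: Proposed new method: the Asp side-chain acid of P is turned over to a peracid (DIC activation, perhydrolysis relayed by DMAP) while the phenol O–H of 6 hydrogen-bonds to a backbone amide C=O of the folded peptide, so the peracid oxygen is delivered in a butterfly transition state to one face of the E-alkene and sets both stereocentres of epoxide 7; the electron-rich aryl epoxide is then opened in the same flask by the ortho phenol at the benzylic carbon (acid-assisted 6-endo, SN2-like, inversion) to close ring C as the 2,3-trans isomer; the closest known reaction types are the aspartyl-peptide peracid epoxidation directed by carbamate N–H or allylic O–H hydrogen bonds and the racemic peracid epoxidation–cyclisation of 2-allylphenols, a phenol not having been used as the directing group nor the cascade run asymmetrically.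

Step 4
Reactants: 8 (2R,3S)-7-(benzyloxy)-2-[3,4-bis(benzyloxy)phenyl]chroman-3-ol
Product: 9 (2R,3S,4S)-7-(benzyloxy)-2-[3,4-bis(benzyloxy)phenyl]-4-(2-ethoxyethoxy)chroman-3-ol
Conditions: DDQ (1.5 equiv), EtOCH2CH2OH (5 equiv), CH2Cl2, rt
Reagents that add atoms: 2-ethoxyethanol, CCOCCO
Why: DDQ benzylic C–H oxidation (hydride abstraction): C4–H is activated like a 2,4-dialkoxybenzyl position by O1 and the 7-benzyloxy group and the cation is trapped by the alcohol, C2 and C3 being untouched and the new C4 centre being lost again on ionisation in step 8.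

Step 5
Reactants: 6 (E)-5-(benzyloxy)-2-{3-[3,4-bis(benzyloxy)phenyl]prop-2-en-1-yl}phenol
Product: 11 (2S,3R)-7-(benzyloxy)-2-[3,4-bis(benzyloxy)phenyl]chroman-3-ol, via (2R,3R)-epoxyphenol 10 (not isolated)
Conditions: ent-P (10 mol%), DIC (2 equiv), 30% aq. H2O2 (2.5 equiv), DMAP (10 mol%), CH2Cl2, 0 °C; then CSA (5 mol%), 0 °C → rt
Reagents that add atoms: hydrogen peroxide, OO
Why: Proposed new method: the same phenol-directed aspartyl-peptide peracid epoxidation and 6-endo ring closure as in step 3, now with the mirror-image peptide, so the peracid oxygen reaches the opposite alkene face (epoxide 10) and SN2-like phenol opening at the benzylic carbon gives the (2S,3R) enantiomer; closest known reaction types are hydrogen-bond-directed aspartyl-peptide peracid epoxidation and acid-mediated phenol opening of aryl epoxides.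

Step 6
Reactants: 11 (2S,3R)-7-(benzyloxy)-2-[3,4-bis(benzyloxy)phenyl]chroman-3-ol
Product: 12 (2S)-7-(benzyloxy)-2-[3,4-bis(benzyloxy)phenyl]chroman-3-one
Conditions: Dess–Martin periodinane (1.5 equiv), wet CH2Cl2, rt
Reagents that add atoms: none
Why: Dess–Martin oxidation of the secondary alcohol under near-neutral conditions, which keeps the now α-keto benzylic C2 centre from enolising.

Step 7
Reactants: 12 (2S)-7-(benzyloxy)-2-[3,4-bis(benzyloxy)phenyl]chroman-3-one
Product: 13 (2S,3S)-7-(benzyloxy)-2-[3,4-bis(benzyloxy)phenyl]chroman-3-ol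
Conditions: LiBH(s-Bu)3 (1.5 equiv), LiBr, THF, −78 °C; then H2O
Reagents that add atoms: none
Why: Diastereoselective ketone reduction with a bulky hydride: LiBH(s-Bu)3 attacks C3 from the face opposite the C2 aryl group, so the new hydroxyl ends up cis to it (the standard trans-to-cis inversion of flavan-3-ols).

Step 8
Reactants: 9 (2R,3S,4S)-7-(benzyloxy)-2-[3,4-bis(benzyloxy)phenyl]-4-(2-ethoxyethoxy)chroman-3-ol; 13 (2S,3S)-7-(benzyloxy)-2-[3,4-bis(benzyloxy)phenyl]chroman-3-ol
Product: 14 hexa-O-benzyl ether of the target (4α→6 linked dimer)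
Conditions: 9 (1 equiv), 13 (4 equiv, excess recovered), Me3SiOTf (0.3 equiv), CH2Cl2, −78 → −40 °C; then aq. NaHCO3
Reagents that add atoms: none
Why: Lewis-acid-promoted SN1 Friedel–Crafts alkylation (flavan-4-yl cation coupling as used for procyanidins): Me3SiOTf ionises the C4 ether to the O1/7-OBn-stabilised benzylic cation, which the excess 13 captures through C6 (para to O1, ortho to 7-OBn, less hindered than C8) on the face anti to the C3 hydroxyl, setting the 3,4-trans (4α) centre.

Step 9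
Reactants: 14 hexa-O-benzyl ether of the target (4α→6 linked dimer)
Product: 15 target
Conditions: H2 (1 atm), Pd(OH)2/C, THF/MeOH/H2O, rt
Reagents that add atoms: none
Why: Catalytic hydrogenolysis of the six benzyl ethers; the benzylic C2–O1 bonds of the flavan units and the C4 diarylmethine survive these neutral conditions and no stereocentre is touched.

## Compound list

1 | 1-[4-(benzyloxy)-2-hydroxyphenyl]ethanone | CC(=O)c1ccc(OCc2ccccc2)cc1O | starting material
2 | 3,4-bis(benzyloxy)benzaldehyde | O=Cc1ccc(OCc2ccccc2)c(OCc2ccccc2)c1 | starting material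
3 | (E)-1-[4-(benzyloxy)-2-hydroxyphenyl]-3-[3,4-bis(benzyloxy)phenyl]prop-2-en-1-one | O=C(/C=C/c1ccc(OCc2ccccc2)c(OCc2ccccc2)c1)c1ccc(OCc2ccccc2)cc1O | intermediate
4 | aryl ethyl carbonate of 3 (2'-O-ethoxycarbonyl chalcone) | CCOC(=O)Oc1cc(OCc2ccccc2)ccc1C(=O)/C=C/c1ccc(OCc2ccccc2)c(OCc2ccccc2)c1 | intermediate (not isolated)
5 | 3-(benzyloxy)-6-{(E)-3-[3,4-bis(benzyloxy)phenyl]prop-2-en-1-ylidene}cyclohexa-2,4-dien-1-one (ortho-quinone methide; exocyclic alkene geometry not defined) | O=C1C=C(OCc2ccccc2)C=CC1=C/C=C/c1ccc(OCc2ccccc2)c(OCc2ccccc2)c1 | intermediate (not isolated)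
6 | (E)-5-(benzyloxy)-2-{3-[3,4-bis(benzyloxy)phenyl]prop-2-en-1-yl}phenol | Oc1cc(OCc2ccccc2)ccc1C/C=C/c1ccc(OCc2ccccc2)c(OCc2ccccc2)c1 | intermediate
7 | 5-(benzyloxy)-2-{[(2S,3S)-3-[3,4-bis(benzyloxy)phenyl]oxiran-2-yl]methyl}phenol (trans-epoxide) | Oc1cc(OCc2ccccc2)ccc1C[C@@H]1O[C@H]1c1ccc(OCc2ccccc2)c(OCc2ccccc2)c1 | intermediate (not isolated)
8 | (2R,3S)-7-(benzyloxy)-2-[3,4-bis(benzyloxy)phenyl]chroman-3-ol (2,3-trans; tri-O-benzylfisetinidol) | O(Cc1ccccc1)c1ccc2c(c1)O[C@H](c1ccc(OCc3ccccc3)c(OCc3ccccc3)c1)[C@@H](O)C2 | intermediate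
9 | (2R,3S,4S)-7-(benzyloxy)-2-[3,4-bis(benzyloxy)phenyl]-4-(2-ethoxyethoxy)chroman-3-ol (2,3-trans; 4-alkoxy cis to 3-OH) | O(Cc1ccccc1)c1ccc2c(c1)O[C@H](c1ccc(OCc3ccccc3)c(OCc3ccccc3)c1)[C@@H](O)[C@H]2OCCOCC | intermediate
10 | 5-(benzyloxy)-2-{[(2R,3R)-3-[3,4-bis(benzyloxy)phenyl]oxiran-2-yl]methyl}phenol (trans-epoxide) | Oc1cc(OCc2ccccc2)ccc1C[C@H]1O[C@@H]1c1ccc(OCc2ccccc2)c(OCc2ccccc2)c1 | intermediate (not isolated)
11 | (2S,3R)-7-(benzyloxy)-2-[3,4-bis(benzyloxy)phenyl]chroman-3-ol (2,3-trans; enantiomer of 8) | O(Cc1ccccc1)c1ccc2c(c1)O[C@@H](c1ccc(OCc3ccccc3)c(OCc3ccccc3)c1)[C@H](O)C2 | intermediate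
12 | (2S)-7-(benzyloxy)-2-[3,4-bis(benzyloxy)phenyl]chroman-3-one | O(Cc1ccccc1)c1ccc2c(c1)O[C@@H](c1ccc(OCc3ccccc3)c(OCc3ccccc3)c1)C(=O)C2 | intermediate
13 | (2S,3S)-7-(benzyloxy)-2-[3,4-bis(benzyloxy)phenyl]chroman-3-ol (2,3-cis; tri-O-benzyl-ent-epifisetinidol) | O(Cc1ccccc1)c1ccc2c(c1)O[C@@H](c1ccc(OCc3ccccc3)c(OCc3ccccc3)c1)[C@@H](O)C2 | intermediate
14 | hexa-O-benzyl ether of 15: upper unit 2R,3S with the C4 aryl α (trans to 3-OH, cis to the 2-aryl), lower unit 2S,3S joined through C6; same spatial arrangement as 15 at all five centres (C4 reads S here only because the benzyl ethers change the CIP ranking) | O(Cc1ccccc1)c1ccc2c(c1)O[C@H](c1ccc(OCc3ccccc3)c(OCc3ccccc3)c1)[C@@H](O)[C@@H]2c1cc2c(cc1OCc1ccccc1)O[C@@H](c1ccc(OCc3ccccc3)c(OCc3ccccc3)c1)[C@@H](O)C2 | intermediate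
15 | (2R,3S,4R)-2-(3,4-dihydroxyphenyl)-4-[(2S,3S)-2-(3,4-dihydroxyphenyl)-3,7-dihydroxychroman-6-yl]chroman-3,7-diol | Oc1ccc2c(c1)O[C@H](c1ccc(O)c(O)c1)[C@@H](O)[C@@H]2c1cc2c(cc1O)O[C@@H](c1ccc(O)c(O)c1)[C@@H](O)C2 | target

## Step count

Total steps: 9. Longest linear sequence: 7 (steps 1, 2, 5, 6, 7, 8, 9).

## Three steps most likely to fail

**Step 3 (and its mirror-image twin, step 5), the proposed peptide-peracid epoxidation–cyclisation.** The risks are low enantioselectivity, oxidation of the electron-rich phenol and 5-exo instead of 6-endo opening. Any cis isomer that leaks from step 3 through an SN1 pathway is compound 13 itself and can be pooled with the nucleophile; 8 and 11 are upgraded by recrystallisation. The fallback uses known chemistry, sets out from 6 and comes back at 8 (and, with the other ketone, at 11). TBSCl/imidazole in DMF gives the tert-butyldimethylsilyl ether of 6 F1. Shi epoxidation with the enantiomer of the D-fructose-derived ketone (1,2:4,5-di-O-isopropylidene-β-D-erythro-2,3-hexodiulo-2,6-pyranose; enantiomer made from L-sorbose), KHSO5 (as 2KHSO5·KHSO4·K2SO4), K2CO3 buffer at pH 10.5, MeCN/CH2(OMe)2/H2O, 0 °C, gives the (2S,3S)-epoxy silyl ether F2. The D-fructose-derived ketone gives R,R-epoxides from E-alkenes of this substitution pattern, so its enantiomer gives S,S. Bu4NF/AcOH in THF followed by CSA frees the phenol (7) and closes ring C to 8. For the other branch the D-fructose-derived ketone itself gives the (2R,3R)-epoxy silyl ether F3, which returns at 11 through 10.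

**Step 4, DDQ oxidation at C4 of a 5-deoxy flavan.** Ring A is less activated than in the catechin series, so the reaction may be slow or compete with oxidation at C2–H. The fallback keeps the chalcone carbonyl oxygen as the C4 leaving group instead of re-installing it; it sets out from 3 and comes back at 14. MOMCl/iPr2NEt gives the 2'-O-methoxymethyl chalcone F4. Juliá–Colonna epoxidation (poly-L-leucine, urea·H2O2, DBU, THF) gives the (αR,βS)-epoxy ketone F5. HCl in MeOH/THF removes the acetal and closes ring C by 6-endo attack at the benzylic carbon to the (2R,3R)-trans-dihydroflavonol F6. NaBH4 in MeOH/THF gives the (2R,3S,4R)-flavan-3,4-diol F7, which is ionised directly by Me3SiOTf under the step 8 conditions in place of 9 to give 14.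

**Step 8, the interflavan coupling.** Both partners carry the same ring A, so self-condensation of 9, attack through C8 and the 4β epimer all compete, and 14 must be separated from them. The fallback blocks ring A of the electrophile; it sets out from 8 and comes back at 15. NBS in CH2Cl2 at −20 °C brominates the most activated position to give the 6-bromo derivative of 8 F8. DDQ/2-ethoxyethanol gives the 6-bromo-4-(2-ethoxyethoxy) electrophile F9, which can no longer act as a nucleophile. Me3SiOTf with only 1.5 equiv of 13 then gives the bromo hexa-O-benzyl dimer F10. H2, Pd(OH)2/C with Et3N removes the bromine and the six benzyl groups in one operation to give 15.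

## Further compounds

F1 | step 3 | tert-butyl{5-(benzyloxy)-2-[(E)-3-[3,4-bis(benzyloxy)phenyl]prop-2-en-1-yl]phenoxy}dimethylsilane | CC(C)(C)[Si](C)(C)Oc1cc(OCc2ccccc2)ccc1C/C=C/c1ccc(OCc2ccccc2)c(OCc2ccccc2)c1
F2 | step 3 | tert-butyldimethylsilyl ether of 7, (2S,3S)-trans-epoxide | CC(C)(C)[Si](C)(C)Oc1cc(OCc2ccccc2)ccc1C[C@@H]1O[C@H]1c1ccc(OCc2ccccc2)c(OCc2ccccc2)c1
F3 | step 3 | tert-butyldimethylsilyl ether of 10, (2R,3R)-trans-epoxide | CC(C)(C)[Si](C)(C)Oc1cc(OCc2ccccc2)ccc1C[C@H]1O[C@@H]1c1ccc(OCc2ccccc2)c(OCc2ccccc2)c1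
F4 | step 4 | (E)-1-[4-(benzyloxy)-2-(methoxymethoxy)phenyl]-3-[3,4-bis(benzyloxy)phenyl]prop-2-en-1-one | COCOc1cc(OCc2ccccc2)ccc1C(=O)/C=C/c1ccc(OCc2ccccc2)c(OCc2ccccc2)c1
F5 | step 4 | [4-(benzyloxy)-2-(methoxymethoxy)phenyl]{(2R,3S)-3-[3,4-bis(benzyloxy)phenyl]oxiran-2-yl}methanone | COCOc1cc(OCc2ccccc2)ccc1C(=O)[C@@H]1O[C@H]1c1ccc(OCc2ccccc2)c(OCc2ccccc2)c1
F6 | step 4 | (2R,3R)-7-(benzyloxy)-2-[3,4-bis(benzyloxy)phenyl]-3-hydroxychroman-4-one (2,3-trans) | O(Cc1ccccc1)c1ccc2c(c1)O[C@H](c1ccc(OCc3ccccc3)c(OCc3ccccc3)c1)[C@@H](O)C2=O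
F7 | step 4 | (2R,3S,4R)-7-(benzyloxy)-2-[3,4-bis(benzyloxy)phenyl]chroman-3,4-diol (2,3-trans-3,4-trans) | O(Cc1ccccc1)c1ccc2c(c1)O[C@H](c1ccc(OCc3ccccc3)c(OCc3ccccc3)c1)[C@@H](O)[C@@H]2O
F8 | step 8 | (2R,3S)-7-(benzyloxy)-2-[3,4-bis(benzyloxy)phenyl]-6-bromochroman-3-ol | O(Cc1ccccc1)c1c(Br)cc2c(c1)O[C@H](c1ccc(OCc3ccccc3)c(OCc3ccccc3)c1)[C@@H](O)C2
F9 | step 8 | (2R,3S,4S)-7-(benzyloxy)-2-[3,4-bis(benzyloxy)phenyl]-6-bromo-4-(2-ethoxyethoxy)chroman-3-ol | O(Cc1ccccc1)c1c(Br)cc2c(c1)O[C@H](c1ccc(OCc3ccccc3)c(OCc3ccccc3)c1)[C@@H](O)[C@H]2OCCOCC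
F10 | step 8 | 6-bromo derivative (upper unit) of 14, 4α→6 linked, configuration as in 14 | O(Cc1ccccc1)c1c(Br)cc2c(c1)O[C@H](c1ccc(OCc3ccccc3)c(OCc3ccccc3)c1)[C@@H](O)[C@@H]2c1cc2c(cc1OCc1ccccc1)O[C@@H](c1ccc(OCc3ccccc3)c(OCc3ccccc3)c1)[C@@H](O)C2
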